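**Assumption:** the target SMILES contains no stereocentre and no stereogenic double bond, so the compound is achiral and no enantiocontrol is needed.

**Retrosynthetic overview**
1. Target ⇒ MOM removal and closure of ring C by one-carbon insertion (DMF-DMA) into a 2,4,6-trihydroxyphenyl benzyl ketone (deoxybenzoin).
2. Deoxybenzoin ⇒ C(α)–C1′ bond between a phenacyl enolonium (α-carbonyl cation from a silyl enol ether and PhI(OH)OTs/BF3·OEt2) and an aryl C–H of the complete, prenylated ring B; both carbons are innately nucleophilic.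
3. Ring B arene ⇒ 2,4-dihydroxybenzaldehyde by MOM protection, Dakin oxidation, ortho-C-prenylation of the phenoxide and O-methylation.
4. Enol ether ⇒ 2′,4′,6′-trihydroxyacetophenone by peracetylation and soft enolisation.
5. Rings A and B are bought as aromatics; ring C (the pyranone) is the only ring formed, and it is formed last.

**Route**

Step 1
Reactants: 1 2,4-dihydroxybenzaldehyde
Product: 2 2,4-bis(methoxymethoxy)benzaldehyde
Conditions: NaH, MOMCl, DMF, 0 °C → rt
Reagents that add atoms: chloromethyl methyl ether (MOMCl), COCCl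
Why: Williamson-type O-alkylation of both phenoxides (MOM protection), NaH being needed for the hydrogen-bonded 2-OH; no stereocentre is formed.

Step 2
Reactants: 2 2,4-bis(methoxymethoxy)benzaldehyde
Product: 4 2,4-bis(methoxymethoxy)phenol, via aryl formate 3 (not isolated)
Conditions: mCPBA, CH2Cl2, 0 °C → rt; aq. NaHCO3 wash; then K2CO3 (cat.), MeOH, rt
Reagents that add atoms: meta-chloroperoxybenzoic acid (mCPBA), OOC(=O)c1cccc(Cl)c1
Why: Baeyer–Villiger (Dakin-type) oxidation in which the electron-rich aryl group migrates in the Criegee intermediate to give the formate, which is methanolysed to the phenol while the MOM ethers stay intact.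

Step 3
Reactants: 4 2,4-bis(methoxymethoxy)phenol
Product: 5 2,4-bis(methoxymethoxy)-6-(3-methylbut-2-en-1-yl)phenol
Conditions: NaH, toluene, 0 °C; prenyl bromide, rt, 16 h
Reagents that add atoms: prenyl bromide (1-bromo-3-methylbut-2-ene), CC(C)=CCBr
Why: ortho-C-alkylation of a sodium phenoxide as a tight ion pair in a non-polar solvent, where the only open ortho position (C6) takes the prenyl group and the alkali-soluble product is separated from the neutral O-prenyl ether by-product.

Step 4
Reactants: 5 2,4-bis(methoxymethoxy)-6-(3-methylbut-2-en-1-yl)phenol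
Product: 6 1,5-bis(methoxymethoxy)-2-methoxy-3-(3-methylbut-2-en-1-yl)benzene
Conditions: MeI, K2CO3, acetone, reflux
Reagents that add atoms: iodomethane, CI
Why: Williamson methylation of the only free phenol fixes the 5′-OMe next to the prenyl group and leaves the two future free hydroxyls as MOM ethers.

Step 5
Reactants: 7 2′,4′,6′-trihydroxyacetophenone
Product: 8 2-acetylbenzene-1,3,5-triyl triacetate
Conditions: Ac2O, pyridine, DMAP (cat.), 0 °C → rt
Reagents that add atoms: acetic anhydride, CC(=O)OC(C)=O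
Why: nucleophilic-catalysed O-acetylation of all three phenols, which makes ring A electron-poor and its ortho oxygens non-nucleophilic for step 7.

Step 6
Reactants: 8 2-acetylbenzene-1,3,5-triyl triacetate
Product: 9 2-[1-(trimethylsilyloxy)ethenyl]benzene-1,3,5-triyl triacetate
Conditions: TMSOTf (1.2 equiv), Et3N, CH2Cl2, 0 °C; concentrate, pentane, filter; used crude
Reagents that add atoms: trimethylsilyl trifluoromethanesulfonate (TMSOTf), C[Si](C)(C)OS(=O)(=O)C(F)(F)F
Why: soft enolisation (silyl triflate plus tertiary amine), in which the more Lewis-basic methyl ketone is silylated much faster than the aryl acetates, gives the terminal silyl enol ether.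

Step 7
Reactants: 9 2-[1-(trimethylsilyloxy)ethenyl]benzene-1,3,5-triyl triacetate; 6 1,5-bis(methoxymethoxy)-2-methoxy-3-(3-methylbut-2-en-1-yl)benzene (2 equiv, excess recovered)
Product: 12 2-[2,4-bis(methoxymethoxy)-5-methoxy-6-(3-methylbut-2-en-1-yl)phenyl]-1-(2,4,6-trihydroxyphenyl)ethan-1-one, via enolonium species 10 (not isolated), via triacetoxy deoxybenzoin 11 (not isolated)
Conditions: PhI(OH)OTs (1.1 equiv), BF3·OEt2 (1.5 equiv), CH2Cl2, −78 °C, 5 min; then 6, −78 → −40 °C; then 7 M NH3 in MeOH, −40 °C → rt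
Reagents that add atoms: none
Why: Proposed new method: the silyl enol ether attacks the BF3-activated trivalent-iodine reagent at oxygen to give the O-bound iodanyl enolate 10, an enolonium (α-carbonyl cation equivalent) whose CH2 terminus is strongly electrophilic, and arene 6 attacks it in a Friedel–Crafts (SN2′-type) step with loss of iodobenzene to form the C(α)–C1′ bond at C4 of 6, the site para to one OMOM and ortho to the other that 5-alkylresorcinol diethers prefer over the position between the two oxygens; the acetates keep ring A from self-arylation and from benzofuranone closure, the oxidant is consumed before the prenyl-bearing arene is added, and ammonia then cleaves the three aryl acetates without enolising the ketone; the closest known reaction type is the hypervalent-iodine enolonium α-arylation of ketone silyl enol ethers with indoles and pyrroles.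

Step 8
Reactants: 12 2-[2,4-bis(methoxymethoxy)-5-methoxy-6-(3-methylbut-2-en-1-yl)phenyl]-1-(2,4,6-trihydroxyphenyl)ethan-1-one
Product: 15 5,7-dihydroxy-3-[2,4-dihydroxy-5-methoxy-6-(3-methylbut-2-en-1-yl)phenyl]-4H-chromen-4-one, via enaminone 13 (not isolated), via bis-MOM isoflavone 14 (not isolated)
Conditions: DMF-DMA (5 equiv), THF, 60 °C; concentrate; then 3 M HCl, MeOH, 50 °C
Reagents that add atoms: N,N-dimethylformamide dimethyl acetal (DMF-DMA), COC(OC)N(C)C
Why: aminomethylenation of the doubly activated CH2 gives the enaminone, whose ortho-hydroxyl closes ring C by addition–elimination of dimethylamine (the classical deoxybenzoin-to-isoflavone synthesis), and acid-catalysed acetal exchange then removes both MOM groups, the prenyl group having no ortho hydroxyl with which to cyclise.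

**Compound list**
1 | 2,4-dihydroxybenzaldehyde | O=Cc1ccc(O)cc1O | starting material
2 | 2,4-bis(methoxymethoxy)benzaldehyde | O=Cc1ccc(OCOC)cc1OCOC | intermediate
3 | 2,4-bis(methoxymethoxy)phenyl formate | O=COc1ccc(OCOC)cc1OCOC | intermediate
4 | 2,4-bis(methoxymethoxy)phenol | Oc1ccc(OCOC)cc1OCOC | intermediate
5 | 2,4-bis(methoxymethoxy)-6-(3-methylbut-2-en-1-yl)phenol | Oc1c(CC=C(C)C)cc(OCOC)cc1OCOC | intermediate
6 | 1,5-bis(methoxymethoxy)-2-methoxy-3-(3-methylbut-2-en-1-yl)benzene | COc1c(CC=C(C)C)cc(OCOC)cc1OCOC | intermediate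
7 | 2′,4′,6′-trihydroxyacetophenone | CC(=O)c1c(O)cc(O)cc1O | starting material
8 | 2-acetylbenzene-1,3,5-triyl triacetate | CC(=O)Oc1cc(OC(C)=O)c(C(C)=O)c(OC(C)=O)c1 | intermediate
9 | 2-[1-(trimethylsilyloxy)ethenyl]benzene-1,3,5-triyl triacetate | C=C(O[Si](C)(C)C)c1c(OC(C)=O)cc(OC(C)=O)cc1OC(C)=O | intermediate
10 | enolonium species: {[1-(2,4,6-triacetoxyphenyl)ethenyl]oxy}(phenyl)iodanyl 4-methylbenzenesulfonate (O-bound trivalent-iodine enolate, BF3-associated) | C=C(OI(c1ccccc1)OS(=O)(=O)c1ccc(C)cc1)c1c(OC(C)=O)cc(OC(C)=O)cc1OC(C)=O | intermediate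
11 | 2-{[2,4-bis(methoxymethoxy)-5-methoxy-6-(3-methylbut-2-en-1-yl)phenyl]acetyl}benzene-1,3,5-triyl triacetate | CC(=O)Oc1cc(OC(C)=O)c(C(=O)Cc2c(OCOC)cc(OCOC)c(OC)c2CC=C(C)C)c(OC(C)=O)c1 | intermediate
12 | 2-[2,4-bis(methoxymethoxy)-5-methoxy-6-(3-methylbut-2-en-1-yl)phenyl]-1-(2,4,6-trihydroxyphenyl)ethan-1-one | O=C(Cc1c(OCOC)cc(OCOC)c(OC)c1CC=C(C)C)c1c(O)cc(O)cc1O | intermediate
13 | 2-[2,4-bis(methoxymethoxy)-5-methoxy-6-(3-methylbut-2-en-1-yl)phenyl]-3-(dimethylamino)-1-(2,4,6-trihydroxyphenyl)prop-2-en-1-one (E/Z mixture) | CN(C)C=C(C(=O)c1c(O)cc(O)cc1O)c1c(OCOC)cc(OCOC)c(OC)c1CC=C(C)C | intermediate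
14 | 3-[2,4-bis(methoxymethoxy)-5-methoxy-6-(3-methylbut-2-en-1-yl)phenyl]-5,7-dihydroxy-4H-chromen-4-one | COCOc1cc(OCOC)c(OC)c(CC=C(C)C)c1-c1coc2cc(O)cc(O)c2c1=O | intermediate
15 | 5,7-dihydroxy-3-[2,4-dihydroxy-5-methoxy-6-(3-methylbut-2-en-1-yl)phenyl]-4H-chromen-4-one | COc1c(O)cc(O)c(-c2coc3cc(O)cc(O)c3c2=O)c1CC=C(C)C | target

**Step count:** 8 steps in total.
**Longest linear sequence:** 6 steps (1 → 2 → 4 → 5 → 6 → 12 → 15; steps 1, 2, 3, 4, 7, 8).

**Three steps most likely to fail, with fallbacks**

Step 7 (enolonium arylation). The risks are capture of the enolonium by tosylate, attack by the prenyl alkene or at C6 of the arene, and partial loss of MOM groups to BF3. The fallback makes the same bond in normal polarity, setting out from 8 (with 6) and returning at 11. Riley oxidation of 8 (SeO2, dioxane, 90 °C) gives the arylglyoxal 2-(oxoacetyl)benzene-1,3,5-triyl triacetate F1. Friedel–Crafts hydroxyalkylation of 6 at C4 by the aldehyde carbon of F1 (hexafluoroisopropanol, rt) gives the racemic α-hydroxy ketone 2-{2-[2,4-bis(methoxymethoxy)-5-methoxy-6-(3-methylbut-2-en-1-yl)phenyl]-2-hydroxyacetyl}benzene-1,3,5-triyl triacetate F2. Acetylation (Ac2O, pyridine) gives the racemic α-acetoxy ketone 2-{2-acetoxy-2-[2,4-bis(methoxymethoxy)-5-methoxy-6-(3-methylbut-2-en-1-yl)phenyl]acetyl}benzene-1,3,5-triyl triacetate F3. SmI2 (THF/MeOH, −78 °C) then cleaves the α-C–OAc bond reductively to give 11, which is ammonolysed as in step 7 to 12.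

Step 3 (ortho-C-prenylation). The risk is that O-alkylation dominates and the yield is low. The fallback sets out from 4 and returns at 5. Tsuji–Trost O-alkylation of 4 with methyl 2-methylbut-3-en-2-yl carbonate and Pd(PPh3)4 (THF, 0 °C → rt) gives the tertiary allyl ether 1-[(2-methylbut-3-en-2-yl)oxy]-2,4-bis(methoxymethoxy)benzene F4. Thermal aromatic Claisen rearrangement of F4 (toluene, 110 °C) delivers the 3-methylbut-2-enyl group to the only free ortho position, giving 5.

Step 8 (ring C closure with free phenols, then deprotection). The risks are O-methylation of the 7-OH by DMF-DMA and slow condensation at the hindered CH2. The fallback sets out from 12 and returns at 15. Crossed Claisen C-formylation of 12 with ethyl formate and NaH (THF, 0 °C → rt) gives, after work-up, the cyclic hemiacetal 3-[2,4-bis(methoxymethoxy)-5-methoxy-6-(3-methylbut-2-en-1-yl)phenyl]-2,5,7-trihydroxychroman-4-one F5 (racemic mixture of diastereomers). HCl/MeOH (50 °C) then dehydrates F5 to the chromone and removes both MOM groups, giving 15.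

**Further compounds**
F1 | step 7 | 2-(oxoacetyl)benzene-1,3,5-triyl triacetate | O=CC(=O)c1c(OC(C)=O)cc(OC(C)=O)cc1OC(C)=O
F2 | step 7 | 2-{2-[2,4-bis(methoxymethoxy)-5-methoxy-6-(3-methylbut-2-en-1-yl)phenyl]-2-hydroxyacetyl}benzene-1,3,5-triyl triacetate (racemic) | CC(=O)Oc1cc(OC(C)=O)c(C(=O)C(O)c2c(OCOC)cc(OCOC)c(OC)c2CC=C(C)C)c(OC(C)=O)c1
F3 | step 7 | 2-{2-acetoxy-2-[2,4-bis(methoxymethoxy)-5-methoxy-6-(3-methylbut-2-en-1-yl)phenyl]acetyl}benzene-1,3,5-triyl triacetate (racemic) | CC(=O)Oc1cc(OC(C)=O)c(C(=O)C(OC(C)=O)c2c(OCOC)cc(OCOC)c(OC)c2CC=C(C)C)c(OC(C)=O)c1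
F4 | step 3 | 1-[(2-methylbut-3-en-2-yl)oxy]-2,4-bis(methoxymethoxy)benzene | C=CC(C)(C)Oc1ccc(OCOC)cc1OCOC
F5 | step 8 | 3-[2,4-bis(methoxymethoxy)-5-methoxy-6-(3-methylbut-2-en-1-yl)phenyl]-2,5,7-trihydroxychroman-4-one (racemic, mixture of diastereomers) | OC1Oc2cc(O)cc(O)c2C(=O)C1c1c(OCOC)cc(OCOC)c(OC)c1CC=C(C)C
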